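**Retrosynthetic overview**
- The angelate is put on last. The cyclopentane (β-hydroxy ketone) comes from a samarium-enolate aldol after oxidative opening of a methylcyclohexene ring (ring B), a ring contraction that turns C–CH3 into the acetyl group.
- The six-membered ring (ring A), its exocyclic methylene and the axial C–O come together from a type 2 carbonyl-ene reaction between an aldehyde and the isopropenyl group.
- The key C–C bond (ring B to the isopropyl-bearing carbon) is made by an Ireland–Claisen [3,3] rearrangement of the isovalerate of a limonene-derived dienol. Iodolactonisation then shifts the alkene and places the leaving oxygen.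
- The epoxy acid comes from (R)-2-chloropropanoic acid by Cornforth-controlled MeMgBr addition and epoxide closure.
- Ring order: ring B is bought, ring A is closed by the ene reaction, and the five-membered ring is closed last by the aldol.

Assumption: dienol 1, the (1R,4R) isomer of p-mentha-2,8-dien-1-ol (hydroxyl trans to isopropenyl, made from (R)-limonene), is taken as purchasable as the single isomer.

**Step 1**
Reactants: 1 (1R,4R)-1-methyl-4-(prop-1-en-2-yl)cyclohex-2-en-1-ol; 2 3-methylbutanoyl chloride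
Product: 3 (1R,4R)-1-methyl-4-(prop-1-en-2-yl)cyclohex-2-en-1-yl 3-methylbutanoate
Conditions: n-BuLi, THF, −78 °C; then 2, −78 to 0 °C
Reagents that add atoms: none
Why: Acylation of the lithium alkoxide of the tertiary allylic alcohol by the acid chloride (ester formation) leaves both stereocentres untouched.

**Step 2**
Reactants: 3 (1R,4R)-1-methyl-4-(prop-1-en-2-yl)cyclohex-2-en-1-yl 3-methylbutanoate
Product: 6 (2RS)-3-methyl-2-[(1R,6R)-3-methyl-6-(prop-1-en-2-yl)cyclohex-2-en-1-yl]butanoic acid, via silyl ketene acetal 4 (not isolated), via trimethylsilyl ester 5 (not isolated)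
Conditions: LiN(iPr)2, THF, −78 °C; Me3SiCl, Et3N, −78 to 50 °C; then 1 M HCl
Reagents that add atoms: chlorotrimethylsilane, C[Si](C)(C)Cl
Why: The Ireland–Claisen [3,3]-sigmatropic rearrangement forms the key C–C bond suprafacially on the ring face that carried the C–O bond, hence trans to the isopropenyl group of the bought stereocentre; the epimer mixture at the acyclic α-carbon is corrected in step 4.

**Step 3**
Reactants: 6 (2RS)-3-methyl-2-[(1R,6R)-3-methyl-6-(prop-1-en-2-yl)cyclohex-2-en-1-yl]butanoic acid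
Product: 8 (3aR,4R,7aS)-7-methyl-3-(propan-2-yl)-4-(prop-1-en-2-yl)-3a,4,5,7a-tetrahydro-1-benzofuran-2(3H)-one (C3 epimers), via iodolactone 7 (not isolated)
Conditions: I2, NaHCO3, MeCN/H2O, 0 °C; then DBU, PhMe, 80 °C
Reagents that add atoms: iodine, II
Why: Iodolactonisation (anti addition, cis-fused γ-lactone) followed by E2 dehydroiodination of the tertiary iodide moves the ring alkene one position and leaves an allylic C–O bond on the carbon that will carry the acetyl group.

**Step 4**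
Reactants: 8 (3aR,4R,7aS)-7-methyl-3-(propan-2-yl)-4-(prop-1-en-2-yl)-3a,4,5,7a-tetrahydro-1-benzofuran-2(3H)-one
Product: 11 (3S,3aR,4R,7aS)-7-methyl-3-(propan-2-yl)-4-(prop-1-en-2-yl)-2,3,3a,4,5,7a-hexahydro-1-benzofuran-2-ol (anomers), via lithium enolate 9 (not isolated), via 3S-lactone 10 (not isolated)
Conditions: LiN(iPr)2, THF, −78 to −30 °C; 2,6-di-tert-butyl-4-methylphenol, −78 °C; iBu2AlH, −78 °C; aq. potassium sodium tartrate
Reagents that add atoms: lithium diisopropylamide, [Li]N(C(C)C)C(C)C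
Why: Kinetic protonation of the planar lactone enolate from the convex face of the cis-fused bicycle puts the isopropyl group on the concave face (3S), and iBu2AlH half-reduction to the lactol follows before this less stable epimer can equilibrate.

**Step 5**
Reactants: 11 (3S,3aR,4R,7aS)-7-methyl-3-(propan-2-yl)-4-(prop-1-en-2-yl)-2,3,3a,4,5,7a-hexahydro-1-benzofuran-2-ol
Product: 13 (1S,2R,4aR,8S,8aR)-7-methyl-4-methylidene-1-(propan-2-yl)-1,2,3,4,4a,5,8,8a-octahydronaphthalene-2,8-diol, via hydroxy aldehyde 12 (not isolated)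
Conditions: Me2AlCl (3 equiv), CH2Cl2, −78 to −20 °C; aq. NaHCO3
Reagents that add atoms: none
Why: A type 2 intramolecular carbonyl-ene reaction of the ring-opened aldehyde with the isopropenyl group, through a chair transition state (isopropyl equatorial, trans ring junction), closes ring A, creates the exocyclic methylene and, as is usual with Me2AlCl, gives the axial alcohol cis to isopropyl.

**Step 6**
Reactants: 13 (1S,2R,4aR,8S,8aR)-7-methyl-4-methylidene-1-(propan-2-yl)-1,2,3,4,4a,5,8,8a-octahydronaphthalene-2,8-diol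
Product: 14 6,7-epoxy-7-methyl-4-methylidene-1-(propan-2-yl)decahydronaphthalene-2,8-diol (oxirane oxygen syn to the 8-hydroxyl, other centres as in 13)
Conditions: VO(acac)2 (5 mol %), t-BuOOH, CH2Cl2, 0 °C to rt
Reagents that add atoms: tert-butyl hydroperoxide, CC(C)(C)OO
Why: Hydroxyl-directed vanadium-catalysed epoxidation by the allylic alcohol oxidises only the ring alkene, syn to the hydroxyl, and leaves the 1,1-disubstituted methylene alone.

**Step 7**
Reactants: 15 (R)-2-chloropropanoic acid; 16 anisole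
Product: 18 (R)-2-chloro-1-(4-methoxyphenyl)propan-1-one, via acid chloride 17 (not isolated)
Conditions: (COCl)2, cat. DMF, CH2Cl2, 0 °C to rt; then 16, AlCl3, CH2Cl2, 0 °C
Reagents that add atoms: oxalyl chloride, O=C(Cl)C(Cl)=O
Why: Friedel–Crafts acylation of anisole (para) with the acid chloride made in the flask proceeds without racemisation of the α-chloro centre.

**Step 8**
Reactants: 18 (R)-2-chloro-1-(4-methoxyphenyl)propan-1-one
Product: 19 (2R,3R)-3-chloro-2-(4-methoxyphenyl)butan-2-ol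
Conditions: MeMgBr, Et2O/PhMe, −78 °C; aq. NH4Cl
Reagents that add atoms: methylmagnesium bromide, C[Mg]Br
Why: Grignard addition under Cornforth (polar Felkin–Anh) control, with C–Cl anti to C=O and attack past the hydrogen, sets the carbinol centre (2R) from the bought chloro centre.

**Step 9**
Reactants: 19 (2R,3R)-3-chloro-2-(4-methoxyphenyl)butan-2-ol
Product: 21 (2S,3S)-2,3-dimethyloxirane-2-carboxylic acid, via chlorohydrin acid 20 (not isolated)
Conditions: RuCl3 hydrate (5 mol %), NaIO4, CCl4/MeCN/H2O, rt; then aq. NaOH, 0 °C; then NaHSO4 to pH 3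
Reagents that add atoms: sodium periodate, [Na+].[O-]I(=O)(=O)=O; water, O
Why: RuO4 degradation of the anisyl ring to a carboxylic acid, then base-induced intramolecular SN2 closure with inversion at the chloride carbon, gives the epoxide with carboxyl cis to the 3-methyl group (epoxyangelic acid) as the 2S,3S enantiomer.

**Step 10**
Reactants: 14 6,7-epoxy-7-methyl-4-methylidene-1-(propan-2-yl)decahydronaphthalene-2,8-diol; 21 (2S,3S)-2,3-dimethyloxirane-2-carboxylic acid
Product: 23 2-O-[(2S,3S)-2,3-dimethyloxirane-2-carbonyl] ester of 14, via mixed anhydride 22 (not isolated)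
Conditions: 21, 2,4,6-trichlorobenzoyl chloride, Et3N, THF, rt; then 14, DMAP, PhMe, 40 °C
Reagents that add atoms: 2,4,6-trichlorobenzoyl chloride, O=C(Cl)c1c(Cl)cc(Cl)cc1Cl
Why: Yamaguchi esterification acylates the less hindered axial 2-hydroxyl, because the 8-hydroxyl sits between the fully substituted oxirane carbon and the ring-fusion methine; no stereocentre is touched.

**Step 11**
Reactants: 23 2-O-[(2S,3S)-2,3-dimethyloxirane-2-carbonyl] ester of 14
Product: 24 8-O-acetyl derivative of 23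
Conditions: Ac2O, Et3N, DMAP, CH2Cl2, rt
Reagents that add atoms: acetic anhydride, CC(=O)OC(C)=O
Why: DMAP-catalysed acetylation of the remaining hindered alcohol installs the acyloxy leaving group alpha to the future ketone.

**Step 12**
Reactants: 24 8-O-acetyl derivative of 23
Product: 25 (1R,2S,3R,4R)-3-[(1S)-1-acetoxy-2-oxopropyl]-5-methylidene-4-(2-oxoethyl)-2-(propan-2-yl)cyclohexyl (2S,3S)-2,3-dimethyloxirane-2-carboxylate
Conditions: H5IO6, THF/Et2O, 0 °C
Reagents that add atoms: orthoperiodic acid, OI(=O)(O)(O)(O)O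
Why: Periodic acid opens the trisubstituted epoxide and cleaves the glycol (oxidative C–C cleavage) to a methyl ketone and an aldehyde, opening ring B while the electron-poor oxirane ester survives.

**Step 13**
Reactants: 25 (1R,2S,3R,4R)-3-[(1S)-1-acetoxy-2-oxopropyl]-5-methylidene-4-(2-oxoethyl)-2-(propan-2-yl)cyclohexyl (2S,3S)-2,3-dimethyloxirane-2-carboxylate
Product: 27 (1R,2S,3aR,6R,7S,7aR)-1-acetyl-2-hydroxy-4-methylidene-7-(propan-2-yl)octahydro-1H-inden-6-yl (2S,3S)-2,3-dimethyloxirane-2-carboxylate, via samarium enolate 26 (not isolated)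
Conditions: SmI2 (2.3 equiv), THF, −78 to −40 °C; aq. NH4Cl
Reagents that add atoms: samarium diiodide, I[Sm]I
Why: SmI2 cleaves the α-acetoxy ketone to a samarium enolate, which closes the cyclopentane by intramolecular aldol addition through a chelated transition state; this gives the cis β-hydroxy ketone with the acetyl group turned away from ring A (allylic strain), hence 1R,2S.

**Step 14**
Reactants: 27 (1R,2S,3aR,6R,7S,7aR)-1-acetyl-2-hydroxy-4-methylidene-7-(propan-2-yl)octahydro-1H-inden-6-yl (2S,3S)-2,3-dimethyloxirane-2-carboxylate; 28 angelic acid, (2Z)-2-methylbut-2-enoic acid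
Product: 30 (1R,2S,3aR,6R,7S,7aR)-1-acetyl-4-methylidene-2-{[(2Z)-2-methylbut-2-enoyl]oxy}-7-(propan-2-yl)octahydro-1H-inden-6-yl (2S,3S)-2,3-dimethyloxirane-2-carboxylate (CNP0300602.1), via mixed anhydride 29 (not isolated)
Conditions: 28, 2,4,6-trichlorobenzoyl chloride, Et3N, PhMe, rt; then 27, DMAP, PhMe, rt to 40 °C
Reagents that add atoms: 2,4,6-trichlorobenzoyl chloride, O=C(Cl)c1c(Cl)cc(Cl)cc1Cl
Why: Yamaguchi esterification with the preformed mixed anhydride of angelic acid acylates the cyclopentanol under mild conditions that avoid Z to E isomerisation and β-elimination.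

**Compound list**
1 | (1R,4R)-1-methyl-4-(prop-1-en-2-yl)cyclohex-2-en-1-ol | CC(=C)[C@H]1C=C[C@](C)(O)CC1 | starting material
2 | 3-methylbutanoyl chloride | CC(C)CC(=O)Cl | starting material
3 | (1R,4R)-1-methyl-4-(prop-1-en-2-yl)cyclohex-2-en-1-yl 3-methylbutanoate | CC(C)CC(=O)O[C@@]1(C)C=C[C@H](C(C)=C)CC1 | intermediate
4 | (E)-trimethylsilyl ketene acetal of 3 | CC(C)/C=C(/O[Si](C)(C)C)O[C@@]1(C)C=C[C@H](C(C)=C)CC1 | intermediate
5 | trimethylsilyl ester of 6 | C[Si](C)(C)OC(=O)C(C(C)C)[C@@H]1C=C(C)CC[C@H]1C(C)=C | intermediate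
6 | (2RS)-3-methyl-2-[(1R,6R)-3-methyl-6-(prop-1-en-2-yl)cyclohex-2-en-1-yl]butanoic acid | OC(=O)C(C(C)C)[C@@H]1C=C(C)CC[C@H]1C(C)=C | intermediate
7 | (3aR,4R,7S,7aS)-7-iodo-7-methyl-3-(propan-2-yl)-4-(prop-1-en-2-yl)hexahydro-1-benzofuran-2(3H)-one (C3 epimers) | O=C1O[C@@H]2[C@@](C)(I)CC[C@@H](C(C)=C)[C@@H]2C1C(C)C | intermediate
8 | (3aR,4R,7aS)-7-methyl-3-(propan-2-yl)-4-(prop-1-en-2-yl)-3a,4,5,7a-tetrahydro-1-benzofuran-2(3H)-one (C3 epimers) | O=C1O[C@@H]2C(C)=CC[C@@H](C(C)=C)[C@@H]2C1C(C)C | intermediate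
9 | lithium enolate of 8 | [Li]OC1=C(C(C)C)[C@H]2[C@H](C(C)=C)CC=C(C)[C@H]2O1 | intermediate
10 | (3S,3aR,4R,7aS)-7-methyl-3-(propan-2-yl)-4-(prop-1-en-2-yl)-3a,4,5,7a-tetrahydro-1-benzofuran-2(3H)-one | O=C1O[C@@H]2C(C)=CC[C@@H](C(C)=C)[C@@H]2[C@@H]1C(C)C | intermediate
11 | (3S,3aR,4R,7aS)-7-methyl-3-(propan-2-yl)-4-(prop-1-en-2-yl)-2,3,3a,4,5,7a-hexahydro-1-benzofuran-2-ol (anomers) | OC1O[C@@H]2C(C)=CC[C@@H](C(C)=C)[C@@H]2[C@@H]1C(C)C | intermediate
12 | (2S)-2-[(1R,2S,6R)-2-hydroxy-3-methyl-6-(prop-1-en-2-yl)cyclohex-3-en-1-yl]-3-methylbutanal (as its aluminium alkoxide) | O=C[C@@H](C(C)C)[C@@H]1[C@H](O)C(C)=CC[C@H]1C(C)=C | intermediate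
13 | (1S,2R,4aR,8S,8aR)-7-methyl-4-methylidene-1-(propan-2-yl)-1,2,3,4,4a,5,8,8a-octahydronaphthalene-2,8-diol | C=C1C[C@@H](O)[C@@H](C(C)C)[C@@H]2[C@H](O)C(C)=CC[C@@H]12 | intermediate
14 | 6,7-epoxy-7-methyl-4-methylidene-1-(propan-2-yl)decahydronaphthalene-2,8-diol (oxirane O syn to 8-OH, other centres as in 13) | C=C1C[C@@H](O)[C@@H](C(C)C)[C@@H]2[C@H](O)[C@]3(C)O[C@@H]3C[C@@H]12 | intermediate
15 | (R)-2-chloropropanoic acid | C[C@@H](Cl)C(=O)O | starting material
16 | anisole | COc1ccccc1 | starting material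
17 | (R)-2-chloropropanoyl chloride | C[C@@H](Cl)C(=O)Cl | intermediate
18 | (R)-2-chloro-1-(4-methoxyphenyl)propan-1-one | C[C@@H](Cl)C(=O)c1ccc(OC)cc1 | intermediate
19 | (2R,3R)-3-chloro-2-(4-methoxyphenyl)butan-2-ol | C[C@@H](Cl)[C@](C)(O)c1ccc(OC)cc1 | intermediate
20 | (2R,3R)-3-chloro-2-hydroxy-2-methylbutanoic acid | C[C@@H](Cl)[C@](C)(O)C(=O)O | intermediate
21 | (2S,3S)-2,3-dimethyloxirane-2-carboxylic acid | C[C@@H]1O[C@]1(C)C(=O)O | intermediate
22 | mixed anhydride of 21 with 2,4,6-trichlorobenzoic acid | C[C@@H]1O[C@]1(C)C(=O)OC(=O)c1c(Cl)cc(Cl)cc1Cl | intermediate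
23 | 2-O-[(2S,3S)-2,3-dimethyloxirane-2-carbonyl] ester of 14 | C=C1C[C@@H](OC(=O)[C@@]4(C)O[C@H]4C)[C@@H](C(C)C)[C@@H]2[C@H](O)[C@]3(C)O[C@@H]3C[C@@H]12 | intermediate
24 | 8-O-acetyl derivative of 23 | C=C1C[C@@H](OC(=O)[C@@]4(C)O[C@H]4C)[C@@H](C(C)C)[C@@H]2[C@H](OC(C)=O)[C@]3(C)O[C@@H]3C[C@@H]12 | intermediate
25 | (1R,2S,3R,4R)-3-[(1S)-1-acetoxy-2-oxopropyl]-5-methylidene-4-(2-oxoethyl)-2-(propan-2-yl)cyclohexyl (2S,3S)-2,3-dimethyloxirane-2-carboxylate | C=C1C[C@@H](OC(=O)[C@@]4(C)O[C@H]4C)[C@@H](C(C)C)[C@H]([C@H](OC(C)=O)C(C)=O)[C@H]1CC=O | intermediate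
26 | samarium enolate from 25 (acetoxy group lost) | C=C1C[C@@H](OC(=O)[C@@]4(C)O[C@H]4C)[C@@H](C(C)C)[C@H](C=C(C)O[Sm](I)I)[C@H]1CC=O | intermediate
27 | (1R,2S,3aR,6R,7S,7aR)-1-acetyl-2-hydroxy-4-methylidene-7-(propan-2-yl)octahydro-1H-inden-6-yl (2S,3S)-2,3-dimethyloxirane-2-carboxylate | C=C1C[C@@H](OC(=O)[C@@]3(C)O[C@H]3C)[C@@H](C(C)C)[C@@H]2[C@@H](C(C)=O)[C@@H](O)C[C@@H]12 | intermediate
28 | angelic acid, (2Z)-2-methylbut-2-enoic acid | C/C=C(/C)C(=O)O | starting material
29 | mixed anhydride of 28 with 2,4,6-trichlorobenzoic acid | C/C=C(/C)C(=O)OC(=O)c1c(Cl)cc(Cl)cc1Cl | intermediate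
30 | (1R,2S,3aR,6R,7S,7aR)-1-acetyl-4-methylidene-2-{[(2Z)-2-methylbut-2-enoyl]oxy}-7-(propan-2-yl)octahydro-1H-inden-6-yl (2S,3S)-2,3-dimethyloxirane-2-carboxylate | C=C1C[C@@H](OC(=O)[C@@]2(C)O[C@H]2C)[C@@H](C(C)C)[C@@H]2[C@@H](C(C)=O)[C@@H](OC(=O)/C(C)=C\C)C[C@@H]12 | target

**Step count**
Total: 14 steps. Longest linear sequence: 11 steps (steps 1 to 6 and 10 to 14); steps 7 to 9 make the epoxy acid and join at step 10.

**Three steps most likely to fail**

Step 5 (carbonyl-ene on a lactol): the free hydroxyl and the second ring alkene may divert the aluminium reagent, and the lactol may not open cleanly. The fallback sets out from 8 and returns at 13. After the same enolate protonation, LiAlH4 replaces iBu2AlH and gives the diol F1. Silylation of both hydroxyls (t-BuMe2SiOTf, 2,6-lutidine) gives the bis(silyl) ether F2. HF·pyridine frees only the primary alcohol to give the mono-silyl alcohol F3. Dess–Martin periodinane gives the aldehyde F4. The Me2AlCl carbonyl-ene is then run on this hydroxyl-free aldehyde to give the silyl-protected ene product F5, and Bu4NF gives 13.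

Step 10 (site-selective esterification of a hindered diol with a hindered acid): the 8-hydroxyl may compete. The fallback sets out from 14 and returns at 27. Both hydroxyls are esterified with excess 21 (same mixed anhydride 22, PhMe, 80 °C) to give the bis-ester F6. H5IO6 cleavage gives the keto aldehyde F7. SmI2 then expels whatever acyloxy group sits alpha to the ketone (here 21 is released) and the aldol closes to 27. Step 11 is skipped.

Step 13 (SmI2 reductive aldol): the aldehyde may be reduced or the aldol may give the wrong relative configuration.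

**Further compounds**
F1 | step 5 | (1S,5R,6R)-6-[(2S)-1-hydroxy-3-methylbutan-2-yl]-2-methyl-5-(prop-1-en-2-yl)cyclohex-2-en-1-ol | OC[C@@H](C(C)C)[C@@H]1[C@H](O)C(C)=CC[C@H]1C(C)=C
F2 | step 5 | bis(tert-butyldimethylsilyl) ether of F1 | CC(C)(C)[Si](C)(C)OC[C@@H](C(C)C)[C@@H]1[C@H](O[Si](C)(C)C(C)(C)C)C(C)=CC[C@H]1C(C)=C
F3 | step 5 | secondary tert-butyldimethylsilyl ether of F1 (primary alcohol free) | OC[C@@H](C(C)C)[C@@H]1[C@H](O[Si](C)(C)C(C)(C)C)C(C)=CC[C@H]1C(C)=C
F4 | step 5 | aldehyde from F3 | O=C[C@@H](C(C)C)[C@@H]1[C@H](O[Si](C)(C)C(C)(C)C)C(C)=CC[C@H]1C(C)=C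
F5 | step 5 | 8-O-(tert-butyldimethylsilyl) ether of 13 | C=C1C[C@@H](O)[C@@H](C(C)C)[C@@H]2[C@H](O[Si](C)(C)C(C)(C)C)C(C)=CC[C@@H]12
F6 | step 10 | 2,8-bis-O-[(2S,3S)-2,3-dimethyloxirane-2-carbonyl] ester of 14 | C=C1C[C@@H](OC(=O)[C@@]4(C)O[C@H]4C)[C@@H](C(C)C)[C@@H]2[C@H](OC(=O)[C@@]5(C)O[C@H]5C)[C@]3(C)O[C@@H]3C[C@@H]12
F7 | step 10 | keto aldehyde from F6 (analogue of 25 with the oxirane ester in place of acetate) | C=C1C[C@@H](OC(=O)[C@@]4(C)O[C@H]4C)[C@@H](C(C)C)[C@H]([C@H](OC(=O)[C@@]5(C)O[C@H]5C)C(C)=O)[C@H]1CC=O
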